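**Plan**

- Cuts: first the bond between C3 of ring A and C7 of ring B, then, together, the two aryl–alkyl bonds of ring A (C1–C8a and C4–C4a). Ring B is cut at C1–C8a (Friedel–Crafts) and at the arene–CH2 bond (Negishi).
- Enabling feature: in ring A the 1,4-related, oxygen-bearing carbons C1 (C=O) and C4 (CH–OH) sit on the neighbouring arene carbons C8a and C4a. C1–C2–C3–C4 plus the C4 oxygen is therefore a furan laid across an aryne, and the adduct is a strained 7-oxabenzonorbornadiene whose oxygen bridge serves as a temporary ring.
- Forward order: the aryne–furan [4+2] gives ring A as the oxabicycle. Ring B is built linearly (Negishi, Friedel–Crafts closure, transfer hydrogenation, ortho-iodination, benzylic oxidation, borylation). A strain-release rhodium-catalysed arylative ring opening joins the halves, hydrogen-atom-transfer hydration/oxidation installs the ring A carbonyl, and two deprotections finish.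
- Stereochemistry: C4 of ring B (R) comes from Noyori transfer hydrogenation. C3 (R) and C4 (S) of ring A come from ligand-controlled exo, syn arylrhodation of the (1R,4S) enantiomer of the racemic oxabicycle (regiodivergent resolution); they are cis because the aryl group enters on the face of the oxygen bridge and the C4–O bond is never broken.

Key step: step 2

Assumption: tetralone numbering is used for both rings. Ring A is the 3-aryl-4,5-dihydroxy-7-methyl unit and ring B the 4,8-dihydroxy-6-methyl unit joined through C7. The target is read as (3R,4S) in ring A (aryl and hydroxyl cis) and (4R) in ring B.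

**Route**

Step 1
Reactants: 1 3-bromo-5-methylphenol
Product: 2 1-(benzyloxy)-3-bromo-5-methylbenzene
Conditions: BnBr (1.1 equiv), K2CO3, DMF, rt
Reagents that add atoms: benzyl bromide, BrCc1ccccc1
Why: Williamson ether synthesis on the phenoxide; benzyl is chosen because it withstands LDA, helps to acidify the neighbouring ring C–H and can be removed late with BCl3.

Step 2
Reactants: 2 1-(benzyloxy)-3-bromo-5-methylbenzene; 3 furan
Product: 6 rac-5-(benzyloxy)-7-methyl-1,4-dihydro-1,4-epoxynaphthalene (cis-bridged 7-oxabenzonorbornadiene), via aryllithium 4 (not isolated), via aryne 5 (not isolated)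
Conditions: LDA (LiN(i-Pr)2, 1.3 equiv), furan (10 equiv), THF, −78 °C → rt
Reagents that add atoms: none
Why: LDA removes the one ring proton of 2 that lies between bromine and the benzyloxy group, and the aryllithium 4 loses LiBr on warming to give the aryne 5, whose strained triple bond joins the carbons that become C4a and C8a of ring A. Furan, used in excess, then adds through its 2- and 5-carbons in a concerted, suprafacial [4+2] cycloaddition, so the C1–C8a and C4–C4a bonds form in the same event; the closest known reaction type is the Diels–Alder trapping by furan of 3-alkoxybenzynes made from 3-haloanisoles and lithium amides. The six-membered carbocycle of ring A is closed by this cycloaddition (both bonds in one transition state, no stepwise ring closure), and with it the oxygen-bridged bicyclo[2.2.1] frame in which the furan oxygen is held between C1 and C4 as a temporary bridge. The two bridgehead stereocentres are formed cis by the geometry of the cycloaddition and as a racemate, as nothing in the flask is chiral; their absolute sense is selected in step 10. The only selectivity needed is in the metalation (the C–H flanked by Br and OBn over the two others, secured by their combined inductive acidification), since the twofold symmetry of furan makes the orientation of the unsymmetrical aryne immaterial and amide addition to 5 is held back by the excess of furan. The ring strain of the bridged alkene of 6 is the driving force on which step 10 draws.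

Step 3
Reactants: 7 2-bromo-5-methylanisole (1-bromo-2-methoxy-4-methylbenzene); 8 (4-ethoxy-4-oxobutyl)zinc bromide
Product: 9 ethyl 4-(2-methoxy-4-methylphenyl)butanoate
Conditions: Pd(OAc)2 (2 mol %), SPhos (4 mol %), THF, rt → 50 °C
Reagents that add atoms: none
Why: Negishi cross-coupling of the aryl bromide with the primary alkylzinc reagent, which tolerates the ester and places the four-carbon chain ortho to the methoxy group.

Step 4
Reactants: 9 ethyl 4-(2-methoxy-4-methylphenyl)butanoate
Product: 11 5-methoxy-7-methyl-3,4-dihydronaphthalen-1(2H)-one, via carboxylic acid 10 (not isolated)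
Conditions: LiOH, THF/MeOH/H2O, rt; 1 M HCl; then Eaton's reagent (P2O5 in MeSO3H), 50 °C
Reagents that add atoms: none
Why: Saponification followed by intramolecular Friedel–Crafts acylation of the acid; only one position ortho to the side chain is free, so a single tetralone can form, and the methyl ether withstands the acidic medium.

Step 5
Reactants: 11 5-methoxy-7-methyl-3,4-dihydronaphthalen-1(2H)-one
Product: 12 (1R)-5-methoxy-7-methyl-1,2,3,4-tetrahydronaphthalen-1-ol
Conditions: RuCl(p-cymene)[(R,R)-TsDPEN] (1 mol %), HCO2H/Et3N (5:2), 35 °C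
Reagents that add atoms: none
Why: Noyori asymmetric transfer hydrogenation, in which the ruthenium hydride/N–H pair of the (R,R)-TsDPEN complex delivers hydride to one face of the aryl ketone; by analogy with 1-tetralone this should give the (R) carbinol, the future C4 of ring B.

Step 6
Reactants: 12 (1R)-5-methoxy-7-methyl-1,2,3,4-tetrahydronaphthalen-1-ol
Product: 13 tert-butyl{[(1R)-5-methoxy-7-methyl-1,2,3,4-tetrahydronaphthalen-1-yl]oxy}dimethylsilane
Conditions: TBSCl, imidazole, DMF, rt
Reagents that add atoms: tert-butyldimethylsilyl chloride, CC(C)(C)[Si](C)(C)Cl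
Why: Standard silylation of the secondary benzylic alcohol; the bulky silyl ether survives organolithium base, shields the carbinol C–H in step 8 and is removed by fluoride at the end.

Step 7
Reactants: 13 tert-butyl{[(1R)-5-methoxy-7-methyl-1,2,3,4-tetrahydronaphthalen-1-yl]oxy}dimethylsilane
Product: 15 tert-butyl{[(1R)-6-iodo-5-methoxy-7-methyl-1,2,3,4-tetrahydronaphthalen-1-yl]oxy}dimethylsilane, via aryllithium 14 (not isolated)
Conditions: n-BuLi (1.5 equiv), TMEDA, Et2O, 0 °C → rt; then I2, THF, −78 °C → rt
Reagents that add atoms: iodine, II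
Why: Directed ortho-metalation; the methoxy group is the only effective directing group (the bulky silyl ether is a poor one) and C6 is its only free ortho position, so lithiation and iodine quench should place iodine between the methoxy and the 7-methyl group without touching the stereocentre.

Step 8
Reactants: 15 tert-butyl{[(1R)-6-iodo-5-methoxy-7-methyl-1,2,3,4-tetrahydronaphthalen-1-yl]oxy}dimethylsilane
Product: 16 (4R)-4-[(tert-butyldimethylsilyl)oxy]-7-iodo-8-methoxy-6-methyl-3,4-dihydronaphthalen-1(2H)-one
Conditions: Rh2(cap)4 (cap = caprolactamate, 1 mol %), t-BuOOH (70 % aq.), NaHCO3, 1,2-dichloroethane, 40 °C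
Reagents that add atoms: tert-butyl hydroperoxide, CC(C)(C)OO
Why: Benzylic C–H oxidation by tert-butylperoxyl radicals; the ring methylene next to the methoxy-bearing arene carbon (C4 of 15) is the only secondary benzylic position, the carbinol C–H is shielded by the silyl group and the aryl methyl is a slower primary site, so the ketone should appear peri to the methoxy group with the (R) centre untouched.

Step 9
Reactants: 16 (4R)-4-[(tert-butyldimethylsilyl)oxy]-7-iodo-8-methoxy-6-methyl-3,4-dihydronaphthalen-1(2H)-one
Product: 17 (4R)-4-[(tert-butyldimethylsilyl)oxy]-8-methoxy-6-methyl-7-(4,4,5,5-tetramethyl-1,3,2-dioxaborolan-2-yl)-3,4-dihydronaphthalen-1(2H)-one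
Conditions: B2pin2, Pd2(dba)3 (2 mol %), SPhos (8 mol %), KOAc, 1,4-dioxane, 100 °C
Reagents that add atoms: bis(pinacolato)diboron, CC1(C)OB(OC1(C)C)B1OC(C)(C)C(C)(C)O1
Why: Miyaura borylation; zerovalent palladium carrying the bulky biaryl phosphine inserts into the doubly ortho-substituted C–I bond and acetate-assisted transmetalation from B2pin2 gives the pinacol boronate under conditions that leave the aryl ketone and the silyl ether alone.

Step 10
Reactants: 6 rac-5-(benzyloxy)-7-methyl-1,4-dihydro-1,4-epoxynaphthalene (2.2 equiv); 17 (4R)-4-[(tert-butyldimethylsilyl)oxy]-8-methoxy-6-methyl-7-(pinacolboryl)-3,4-dihydronaphthalen-1(2H)-one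
Product: 18 (1S,2R)-8-(benzyloxy)-2-[(5R)-5-[(tert-butyldimethylsilyl)oxy]-1-methoxy-3-methyl-8-oxo-5,6,7,8-tetrahydronaphthalen-2-yl]-6-methyl-1,2-dihydronaphthalen-1-ol (aryl and hydroxyl cis)
Conditions: [Rh(cod)Cl]2 (2.5 mol %), PPF-P(t-Bu)2 (1-[2-(diphenylphosphino)ferrocenyl]ethyl-di-tert-butylphosphine, 6 mol %; the hand that gives the (1S,2R) series, fixed in a pilot run on the parent oxabicycle), Cs2CO3 (5 M aq., 1 equiv), THF, rt → 50 °C
Reagents that add atoms: none
Why: Lautens-type rhodium-catalysed asymmetric ring opening with an arylboron reagent, in which the arylrhodium formed by transmetalation adds syn across the exo face of the strained alkene and β-oxygen elimination opens the bridge so that aryl and hydroxyl emerge cis, while the chiral ligand decides which alkene carbon is arylated: in (1R,4S)-6 this is C3 next to the benzyloxy-flanked bridgehead (giving 18 with C3 R and the retained C4–O bond S), and in (1S,4R)-6 it is the other carbon, so the mirror-image substrate ends as a separable constitutional isomer (regiodivergent resolution).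

Step 11
Reactants: 18 (1S,2R)-8-(benzyloxy)-2-[ring B aryl]-6-methyl-1,2-dihydronaphthalen-1-ol
Product: 19 the 1-O-tert-butyldimethylsilyl ether of 18, (1S,2R) retained
Conditions: TBSOTf, 2,6-lutidine, CH2Cl2, −78 → 0 °C
Reagents that add atoms: tert-butyldimethylsilyl trifluoromethanesulfonate, CC(C)(C)[Si](C)(C)OS(=O)(=O)C(F)(F)F
Why: Silylation of the hindered secondary carbinol with the silyl triflate and a non-nucleophilic base, needed so that only the new carbinol is oxidised in step 12 and the ionisable ring A benzylic oxygen is masked in step 13.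

Step 12
Reactants: 19 bis-silyl ether of the coupled dihydronaphthalene
Product: 21 (3R,4S)-5-(benzyloxy)-4-[(tert-butyldimethylsilyl)oxy]-3-[(5R)-5-[(tert-butyldimethylsilyl)oxy]-1-methoxy-3-methyl-8-oxo-5,6,7,8-tetrahydronaphthalen-2-yl]-7-methyl-3,4-dihydronaphthalen-1(2H)-one, via benzylic alcohol 20 (not isolated)
Conditions: Co(acac)2 (20 mol %), PhSiH3, O2 (1 atm), THF/i-PrOH, rt; then Dess–Martin periodinane, NaHCO3, CH2Cl2, rt
Reagents that add atoms: dioxygen, O=O
Why: Mukaiyama hydration followed by oxidation; a cobalt hydride delivers a hydrogen atom to C2 of the styrene-type double bond to give the benzylic C1 radical, which traps O2 (Markovnikov oxygenation), and Dess–Martin oxidation converges the alcohol epimers and any ketone already formed on the C1 ketone, the C3 and C4 centres taking no part.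

Step 13
Reactants: 21 fully protected bis-tetralone
Product: 22 (3R,4S)-4-[(tert-butyldimethylsilyl)oxy]-3-[(5R)-5-[(tert-butyldimethylsilyl)oxy]-1-hydroxy-3-methyl-8-oxo-5,6,7,8-tetrahydronaphthalen-2-yl]-5-hydroxy-7-methyl-3,4-dihydronaphthalen-1(2H)-one
Conditions: BCl3 (1 M in CH2Cl2, 5 equiv), C6HMe5 (3 equiv), CH2Cl2, −78 → −40 °C; MeOH, then aq. NaHCO3
Reagents that add atoms: none
Why: Boron trichloride cleaves the aryl benzyl ether (the benzyl cation being trapped by pentamethylbenzene) and, through a six-membered chelate with the ring B carbonyl, the peri methyl ether, while at low temperature the two silyl ethers and both ketones should survive.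

Step 14
Reactants: 22 bis-silyl ether of the target
Product: 23 (3R,4S)-4,5-dihydroxy-3-[(5R)-1,5-dihydroxy-3-methyl-8-oxo-5,6,7,8-tetrahydronaphthalen-2-yl]-7-methyl-3,4-dihydronaphthalen-1(2H)-one (CNP0228272.3)
Conditions: HF·pyridine, pyridine/THF, 0 °C → rt
Reagents that add atoms: none
Why: Fluoride-driven cleavage of both silyl ethers (strong Si–F bond) under buffered conditions that do not ionise the benzylic C–O bonds, so the two carbinol centres should be released without epimerisation or dehydration to a naphthol.

**Compound list**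

1 | 3-bromo-5-methylphenol | Cc1cc(O)cc(Br)c1 | starting material
2 | 1-(benzyloxy)-3-bromo-5-methylbenzene | Cc1cc(Br)cc(OCc2ccccc2)c1 | intermediate
3 | furan | c1ccoc1 | starting material
4 | [2-(benzyloxy)-6-bromo-4-methylphenyl]lithium | Cc1cc(Br)c([Li])c(OCc2ccccc2)c1 | intermediate
5 | 3-(benzyloxy)-5-methylbenzyne | CC1=CC#CC(OCc2ccccc2)=C1 | intermediate
6 | rac-5-(benzyloxy)-7-methyl-1,4-dihydro-1,4-epoxynaphthalene | Cc1cc(OCc2ccccc2)c2c(c1)C1C=CC2O1 | intermediate
7 | 2-bromo-5-methylanisole | COc1cc(C)ccc1Br | starting material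
8 | (4-ethoxy-4-oxobutyl)zinc bromide | CCOC(=O)CCC[Zn]Br | starting material
9 | ethyl 4-(2-methoxy-4-methylphenyl)butanoate | CCOC(=O)CCCc1ccc(C)cc1OC | intermediate
10 | 4-(2-methoxy-4-methylphenyl)butanoic acid | OC(=O)CCCc1ccc(C)cc1OC | intermediate
11 | 5-methoxy-7-methyl-3,4-dihydronaphthalen-1(2H)-one | COc1cc(C)cc2c1CCCC2=O | intermediate
12 | (1R)-5-methoxy-7-methyl-1,2,3,4-tetrahydronaphthalen-1-ol | COc1cc(C)cc2c1CCC[C@H]2O | intermediate
13 | tert-butyl{[(1R)-5-methoxy-7-methyl-1,2,3,4-tetrahydronaphthalen-1-yl]oxy}dimethylsilane | COc1cc(C)cc2c1CCC[C@H]2O[Si](C)(C)C(C)(C)C | intermediate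
14 | 6-lithio derivative of 13 (lithium between methoxy and methyl) | COc1c([Li])c(C)cc2c1CCC[C@H]2O[Si](C)(C)C(C)(C)C | intermediate
15 | tert-butyl{[(1R)-6-iodo-5-methoxy-7-methyl-1,2,3,4-tetrahydronaphthalen-1-yl]oxy}dimethylsilane | COc1c(I)c(C)cc2c1CCC[C@H]2O[Si](C)(C)C(C)(C)C | intermediate
16 | (4R)-4-[(tert-butyldimethylsilyl)oxy]-7-iodo-8-methoxy-6-methyl-3,4-dihydronaphthalen-1(2H)-one | COc1c(I)c(C)cc2c1C(=O)CC[C@H]2O[Si](C)(C)C(C)(C)C | intermediate
17 | (4R)-4-[(tert-butyldimethylsilyl)oxy]-8-methoxy-6-methyl-7-(4,4,5,5-tetramethyl-1,3,2-dioxaborolan-2-yl)-3,4-dihydronaphthalen-1(2H)-one | COc1c(B2OC(C)(C)C(C)(C)O2)c(C)cc2c1C(=O)CC[C@H]2O[Si](C)(C)C(C)(C)C | intermediate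
18 | (1S,2R)-8-(benzyloxy)-2-[(5R)-5-[(tert-butyldimethylsilyl)oxy]-1-methoxy-3-methyl-8-oxo-5,6,7,8-tetrahydronaphthalen-2-yl]-6-methyl-1,2-dihydronaphthalen-1-ol | Cc1cc(OCc3ccccc3)c2c(c1)C=C[C@H](c1c(C)cc3c(c1OC)C(=O)CC[C@H]3O[Si](C)(C)C(C)(C)C)[C@@H]2O | intermediate
19 | 1-O-tert-butyldimethylsilyl ether of 18 | Cc1cc(OCc3ccccc3)c2c(c1)C=C[C@H](c1c(C)cc3c(c1OC)C(=O)CC[C@H]3O[Si](C)(C)C(C)(C)C)[C@@H]2O[Si](C)(C)C(C)(C)C | intermediate
20 | (3R,4S)-5-(benzyloxy)-4-[(tert-butyldimethylsilyl)oxy]-3-[ring B aryl as in 19]-7-methyl-1,2,3,4-tetrahydronaphthalen-1-ol, both C1 epimers | Cc1cc(OCc3ccccc3)c2c(c1)C(O)C[C@H](c1c(C)cc3c(c1OC)C(=O)CC[C@H]3O[Si](C)(C)C(C)(C)C)[C@@H]2O[Si](C)(C)C(C)(C)C | intermediate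
21 | (3R,4S)-5-(benzyloxy)-4-[(tert-butyldimethylsilyl)oxy]-3-[(5R)-5-[(tert-butyldimethylsilyl)oxy]-1-methoxy-3-methyl-8-oxo-5,6,7,8-tetrahydronaphthalen-2-yl]-7-methyl-3,4-dihydronaphthalen-1(2H)-one | Cc1cc(OCc3ccccc3)c2c(c1)C(=O)C[C@H](c1c(C)cc3c(c1OC)C(=O)CC[C@H]3O[Si](C)(C)C(C)(C)C)[C@@H]2O[Si](C)(C)C(C)(C)C | intermediate
22 | (3R,4S)-4-[(tert-butyldimethylsilyl)oxy]-3-[(5R)-5-[(tert-butyldimethylsilyl)oxy]-1-hydroxy-3-methyl-8-oxo-5,6,7,8-tetrahydronaphthalen-2-yl]-5-hydroxy-7-methyl-3,4-dihydronaphthalen-1(2H)-one | Cc1cc(O)c2c(c1)C(=O)C[C@H](c1c(C)cc3c(c1O)C(=O)CC[C@H]3O[Si](C)(C)C(C)(C)C)[C@@H]2O[Si](C)(C)C(C)(C)C | intermediate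
23 | (3R,4S)-4,5-dihydroxy-3-[(5R)-1,5-dihydroxy-3-methyl-8-oxo-5,6,7,8-tetrahydronaphthalen-2-yl]-7-methyl-3,4-dihydronaphthalen-1(2H)-one | Cc1cc(O)c2c(c1)C(=O)C[C@H](c1c(C)cc3c(c1O)C(=O)CC[C@H]3O)[C@@H]2O | target

**Count and risks**

Total step count: 14. Longest linear sequence: 12 steps (steps 3–9, then 10–14). The ring A arm contributes steps 1 and 2 before the union.

Most likely to fail:

Step 10. The doubly ortho-substituted aryl group may pass from boron to monovalent rhodium too slowly, so that protodeboronation wins. The ligand may also control incompletely which alkene carbon is arylated, which would erode both regio- and enantiopurity. Even when the step works as designed, half of the aryl donor is spent on the mirror-image substrate. The fallback sets out from 6 and 16 and comes back at 18. Racemic 6 is resolved by preparative chromatography on a chiral stationary phase to give (1R,4S)-5-(benzyloxy)-7-methyl-1,4-dihydro-1,4-epoxynaphthalene F1. F1 is then joined with the aryl iodide 16 under reductive palladium catalysis (PdCl2(PPh3)2, Zn powder, ZnCl2, Et3N, THF, 60 °C). Oxidative addition of the iodide to zerovalent palladium replaces the boron-to-rhodium transfer, and exo syn carbopalladation followed by β-oxygen elimination again gives the cis arrangement. The stereochemistry then rests on the resolved substrate. As the achiral catalyst does not choose between the two alkene carbons, 18 has to be separated from its regioisomer by chromatography.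

Step 7. Metalation at the hindered position between methoxy and methyl may be slow enough for deprotonation at the benzylic methylene beside the methoxy group, or at the silyloxy-bearing carbon (followed by silyl migration), to compete. The fallback sets out from 13 and comes back at 15 without new compounds: electrophilic aromatic iodination (N-iodosuccinimide, CF3CO2H cat., MeCN, 0 °C). The bulky electrophile should avoid the position para to the methoxy group (C8), which is buttressed by the 7-methyl group and the peri silyloxy-bearing carbon, and take C6.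

Step 13. The Lewis acid may ionise the ring A benzylic C4–O bond (epimerisation, or elimination towards a naphthol) or strip a silyl group before both ethers are cleaved. The fallback sets out from 21 and comes back at 22. Hydrogenolysis (H2 1 atm, Pd/C, EtOAc, rt) removes the benzyl group under neutral conditions to give (3R,4S)-4-[(tert-butyldimethylsilyl)oxy]-3-[(5R)-5-[(tert-butyldimethylsilyl)oxy]-1-methoxy-3-methyl-8-oxo-5,6,7,8-tetrahydronaphthalen-2-yl]-5-hydroxy-7-methyl-3,4-dihydronaphthalen-1(2H)-one F2. Chelation-controlled demethylation of the methoxy group peri to the ring B carbonyl with MgI2·OEt2 (toluene, 60 °C) then gives 22.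

Further compounds
F1 | step 10 | (1R,4S)-5-(benzyloxy)-7-methyl-1,4-dihydro-1,4-epoxynaphthalene | Cc1cc(OCc2ccccc2)c2c(c1)[C@H]1C=C[C@@H]2O1
F0 | step 7 | none | none
F2 | step 13 | (3R,4S)-4-[(tert-butyldimethylsilyl)oxy]-3-[(5R)-5-[(tert-butyldimethylsilyl)oxy]-1-methoxy-3-methyl-8-oxo-5,6,7,8-tetrahydronaphthalen-2-yl]-5-hydroxy-7-methyl-3,4-dihydronaphthalen-1(2H)-one | Cc1cc(O)c2c(c1)C(=O)C[C@H](c1c(C)cc3c(c1OC)C(=O)CC[C@H]3O[Si](C)(C)C(C)(C)C)[C@@H]2O[Si](C)(C)C(C)(C)C
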